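To choose among these recipes, take first the loading x of Qc, the moles of Qc per mole of Qa charged.

| setting | Monday's | Sunday's | Wednesday's | birch | elm | larch | maple |
|---|---|---|---|---|---|---|---|
| Qa | 15 mM (fed, over 6.0 min) | 26 mM (fed, over 6.0 min) | 12 mM (fed, over 6.0 min) | 12 mM (fed, over 6.0 min) | 20 mM (fed, over 2.0 min) | 12 mM (fed, over 20 min) | 12 mM (fed, over 6.0 min) |
| Qc | 9.8 mol% | 9.8 mol% | 9.2 mol% | 9.8 mol% | 2.5 mol% | 9.8 mol% | 30 mol% |
| remark | run made earlier | run made earlier | run made earlier |  |  |  |  |
| time |  |  |  | 80 min | 80 min | 80 min | 80 min |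

- Monday's (time / min: Qb / %, Qa / %): 5.00: 17.6, 60.6; 8.00: 36.3, 50.7; 15.0: 61.7, 19.1; 30.0: 75.4, 3.8; 60.0: 79.0, 0.2
- Sunday's (time / min: Qb / %, Qa / %): 12.0: 68.4, 12.8; 25.0: 79.8, 1.3; 30.0: 80.3, 0; 50.0: 80.4, 0; 60.0: 81.4, 0
- Wednesday's (time / min: Qb / %, Qa / %): 5.00: 14.0, 65.4; 15.0: 53.5, 27.4; 25.0: 67.5, 10.3; 40.0: 74.2, 2.5; 60.0: 76.9, 0

(each reading ± 0.5 percentage points)

* all flasks from highest to lowest amount of Qb, in percent of the Qa charged, at 80 min (birch / elm / larch / maple)
* the amount of Qb, in percent of the Qa charged of the flask you put first, at 80 min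
* the amount of Qb, in percent of the Qa charged of the flask you put last, at 80 min

- percentages count the whole charge, also what has not yet gone in

The earlier runs show a leak: at 60.0 min Monday's run holds 79.0% of Qb and 0.2% of Qa, so 20.8% of the charge has gone elsewhere. Take growth as proportional to [Qc][Qa]. A loss first order in Qa would then shrink in share as the charge rises, but Sunday's charge is 1.73 times Monday's at the same x, and Qb moves from 79.0% to 81.4%. A loss proportional to the square of [Qa] fits better: loss over growth then goes as [Qa]/[Qc], a selectivity factor in which the charge cancels and the inverse of x stays. So the share of Qb can be written Y = x/(x + xb). Wednesday's run has the charge of birch and maple, with 0% of Qa and 76.9% of Qb at 60.0 min, and it gives xb = 0.0276, the break-even loading, at which growth and loss take equal shares of Qa.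

My own reckoning from this rule gives birch 78.0%, maple 91.6% and elm 47.5%, the last rougher, as elm's charge and feed differ from Wednesday's. Larch has birch's x, and the rule gives it no number. Late in Wednesday's run, though, the readings of Qa fall by a factor e in 10.6 min, and larch's feed of 20 min lasts longer than that, while birch's feed of 6.0 min is shorter. So my reckoning expects a lower peak of Qa in larch than in birch, and with a loss that goes as the square of [Qa] it ranks larch above birch.

The forecast gives maple > larch > birch > elm, with 92% at the top and 43% at the bottom, saying of elm: “very low Qc and near-batch addition, so the loss dominates”. It shares my order and differs from my elm, 47.5%.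

The flasks give maple > larch > birch > elm: maple 92.6%, larch 82.4%, birch 78.0%, elm 47.3%.

    Qa + Qb → Qe (k = 0.375 M⁻¹ min⁻¹)
    Qa + Qd → Qb + Qd, rate k2*[Qd]*[Qa] (k = 76.0 M⁻¹ min⁻¹)
    Qa + Qc → Qd + Qb (k = 63.4 M⁻¹ min⁻¹)
    2 Qa → Qf (k = 2.18 M⁻¹ min⁻¹)

Maple holds 92.6% of Qb against the 91.6% of the break-even rule, and at 6.91 min its Qa goes to Qb through Qd 5.6 times as fast as through Qc. The same rule at 12 mol% of Qc, all else as in maple, gives 81.3%, and that flask holds 81.5%.

The readings were computed for an exercise, and the scatter is random.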